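**Plan**

- Retrosynthesis (azulene numbering): cut the tertiary ester C1–O–acyl bond, the two epoxide C–O bonds (back to a C5=C6 alkene) and the C1–isopropyl bond (back to a C1 ketone). Then cut, in one operation, the ring bonds C8–C8a and C5–C6 of the cycloheptane, and last the C3a–CH3 bond.
- Enabling feature: C8 is a carbinol carbon bonded to C8a, which is α to a carbonyl once C1 is a ketone (aldol retron). The C5/C6 epoxide is a masked trisubstituted alkene of the seven-membered ring whose carbons end an allyl and a 2-methylallyl group (metathesis retron). The C6–C7–C8 piece is 3-methylbut-3-enal.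
- Forward: the five-membered ring comes first (3-allylcyclopentenone, methyl conjugate addition, enolate stored as silyl enol ether). The seven-membered ring is then annulated onto C8a/C3a in one flask (aldol, silylation, ring-closing metathesis). Isopropyl addition, acylation, desilylation, epoxidation and debenzylation finish the route.
- Stereochemistry: C3a from ligand-controlled conjugate addition; C8a and C8 from the aldol (approach anti to the allyl group, chair transition state); C1 from addition anti to the C8a substituent; C5/C6 from oxygen delivery by the C8 hydroxyl.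

Key step: step 4

Remark: the acyl group is taken to sit on the tertiary C1 oxygen with C8–OH free, as drawn; azulene numbering is used for the bicycle (C1 carbinol carbon with isopropyl, C3a methyl-bearing fusion carbon, C5/C6 epoxide carbons, C8 carbinol CH, C8a fusion CH).

**Route**

Step 1
Reactants: 1 3-ethoxycyclopent-2-en-1-one
Product: 3 3-(prop-2-en-1-yl)cyclopent-2-en-1-one, via tertiary allylic carbinol 2 (not isolated)
Conditions: CH2=CHCH2MgBr, THF, 0 °C; then 1 M HCl, 0 °C
Reagents that add atoms: allylmagnesium bromide C=CC[Mg]Br; water O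
Why: The Stork–Danheiser sequence (1,2-addition of the Grignard reagent to the vinylogous ester, then acid hydrolysis of the enol ether with loss of the tertiary hydroxyl) should give the 3-substituted enone, and no stereocentre is formed.

Step 2
Reactants: 3 3-(prop-2-en-1-yl)cyclopent-2-en-1-one
Product: 5 (R)-triethyl{[3-methyl-3-(prop-2-en-1-yl)cyclopent-1-en-1-yl]oxy}silane, via dimethylaluminium enolate 4 (not isolated)
Conditions: Me3Al, Cu(OTf)2 (5 mol %), chiral N-heterocyclic carbene ligand (5 mol %), THF, −78 °C; then Et3SiOTf, −78 to 0 °C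
Reagents that add atoms: trimethylaluminium C[Al](C)C; triethylsilyl trifluoromethanesulfonate CC[Si](CC)(CC)OS(=O)(=O)C(F)(F)F
Why: Copper-catalysed asymmetric conjugate addition of methyl to the β-substituted cyclopentenone should set the quaternary centre as (R) under control of the chiral ligand (enantiomer chosen accordingly), and O-silylation of the aluminium enolate fixes the enol double bond on the side of the quaternary carbon.

Step 3
Reactants: 6 3-methylbut-3-en-1-ol
Product: 7 3-methylbut-3-enal
Conditions: Dess–Martin periodinane, CH2Cl2, 0 °C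
Reagents that add atoms: none
Why: Dess–Martin oxidation of the primary alcohol at low temperature should give the β,γ-unsaturated aldehyde without migration of the alkene into conjugation, and no stereocentre is formed.

Step 4
Reactants: 5 (R)-triethyl{[3-methyl-3-(prop-2-en-1-yl)cyclopent-1-en-1-yl]oxy}silane; 7 3-methylbut-3-enal
Product: 11 (3aR,8S,8aS)-8-[(tert-butyldimethylsilyl)oxy]-3a,6-dimethyl-3,3a,4,7,8,8a-hexahydroazulen-1(2H)-one, via lithium enolate 8 (not isolated), via lithium aldolate 9 (not isolated), via silylated diene 10 (not isolated)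
Conditions: MeLi, THF, 0 to 23 °C; then 7, −78 °C; then t-BuMe2SiOTf, −78 to 0 °C; then second-generation Grubbs catalyst (5 mol %), toluene, 60 °C
Reagents that add atoms: tert-butyldimethylsilyl trifluoromethanesulfonate CC(C)(C)[Si](C)(C)OS(=O)(=O)C(F)(F)F
Why: MeLi cleaves the Si–O bond of 5 to the regiodefined lithium enolate 8, which adds to aldehyde 7 through a closed six-membered chair transition state to form the C8–C8a bond; silylation of aldolate 9 in the flask gives diene 10, and the ruthenium alkylidene then closes the ring between the allyl and 2-methylallyl termini (ring-closing metathesis, loss of ethene) to form the C5=C6 bond, later the epoxide C–C bond. The closest known reaction types are the lithium-enolate aldol addition of silyl enol ethers obtained by conjugate addition–trapping and ring-closing metathesis to trisubstituted cycloheptenes in hydroazulene synthesis. The only ring closed is the seven-membered ring, by ring-closing metathesis of a monosubstituted onto a 1,1-disubstituted alkene with both new sp2 carbons endocyclic. C8a is controlled by the neighbouring quaternary C3a, the aldehyde approaching the enolate face anti to the larger allyl group (syn to methyl), which leads to the trans ring fusion; C8 is controlled by the fixed E(O) geometry of the cyclic enolate in the chair transition state, which leads to the anti aldol (8S). The step needs regiocontrol of the enolate, secured by the silyl enol ether made in step 2, and chemoselective metathesis, secured because the allyl and 2-methylallyl groups are the only alkenes and can only close the seven-membered ring.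

Step 5
Reactants: 11 (3aR,8S,8aS)-8-[(tert-butyldimethylsilyl)oxy]-3a,6-dimethyl-3,3a,4,7,8,8a-hexahydroazulen-1(2H)-one
Product: 12 (1R,3aR,8S,8aS)-8-[(tert-butyldimethylsilyl)oxy]-3a,6-dimethyl-1-(propan-2-yl)-1,2,3,3a,4,7,8,8a-octahydroazulen-1-ol
Conditions: i-PrMgCl, LaCl3·2LiCl, THF, 0 °C; then aq NH4Cl
Reagents that add atoms: isopropylmagnesium chloride CC(C)[Mg]Cl
Why: Lanthanum-promoted Grignard 1,2-addition (enolisation and β-hydride reduction suppressed) should occur on the cyclopentanone face anti to the C8a substituent and the 3a-methyl, which sets C1 as (R) with the hydroxyl cis to the angular methyl.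

Step 6
Reactants: 13 4-(benzyloxy)-3-methoxybenzoic acid
Product: 14 4-(benzyloxy)-3-methoxybenzoyl chloride
Conditions: (COCl)2, DMF (cat.), CH2Cl2, 0 to 23 °C
Reagents that add atoms: oxalyl chloride ClC(=O)C(Cl)=O
Why: Acid chloride formation through the Vilsmeier-type chloroiminium intermediate is routine for alkoxybenzoic acids, and no stereocentre is involved.

Step 7
Reactants: 12 (1R,3aR,8S,8aS)-8-[(tert-butyldimethylsilyl)oxy]-3a,6-dimethyl-1-(propan-2-yl)-1,2,3,3a,4,7,8,8a-octahydroazulen-1-ol; 14 4-(benzyloxy)-3-methoxybenzoyl chloride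
Product: 15 (1R,3aR,8S,8aS)-8-[(tert-butyldimethylsilyl)oxy]-3a,6-dimethyl-1-(propan-2-yl)-1,2,3,3a,4,7,8,8a-octahydroazulen-1-yl 4-(benzyloxy)-3-methoxybenzoate
Conditions: LiN(SiMe3)2, THF, −78 °C; then 14, −78 to 0 °C
Reagents that add atoms: none
Why: O-acylation of the lithium alkoxide of the hindered tertiary alcohol by the aroyl chloride (nucleophilic acyl substitution) should give the tertiary ester with C1 unchanged, the low temperature limiting silyl migration from O8.

Step 8
Reactants: 15 (1R,3aR,8S,8aS)-8-[(tert-butyldimethylsilyl)oxy]-3a,6-dimethyl-1-(propan-2-yl)-1,2,3,3a,4,7,8,8a-octahydroazulen-1-yl 4-(benzyloxy)-3-methoxybenzoate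
Product: 16 (1R,3aR,8S,8aS)-8-hydroxy-3a,6-dimethyl-1-(propan-2-yl)-1,2,3,3a,4,7,8,8a-octahydroazulen-1-yl 4-(benzyloxy)-3-methoxybenzoate
Conditions: HF·pyridine, THF/pyridine, 0 to 23 °C
Reagents that add atoms: none
Why: Desilylation with HF·pyridine frees the C8 hydroxyl under weakly acidic conditions in which no alkoxide forms, so acyl migration from the tertiary ester is not expected and no stereocentre changes.

Step 9
Reactants: 16 (1R,3aR,8S,8aS)-8-hydroxy-3a,6-dimethyl-1-(propan-2-yl)-1,2,3,3a,4,7,8,8a-octahydroazulen-1-yl 4-(benzyloxy)-3-methoxybenzoate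
Product: 17 (1R,3aR,5S,6R,8S,8aS)-5,6-epoxy-8-hydroxy-3a,6-dimethyl-1-(propan-2-yl)decahydroazulen-1-yl 4-(benzyloxy)-3-methoxybenzoate
Conditions: VO(acac)2 (5 mol %), t-BuOOH, CH2Cl2, 0 to 23 °C
Reagents that add atoms: tert-butyl hydroperoxide CC(C)(C)OO
Why: Vanadium-catalysed hydroxyl-directed epoxidation of the homoallylic alcohol should deliver oxygen to the alkene face syn to the C8 hydroxyl (opposite to the 3a-methyl), setting C5 as (S) and C6 as (R).

Step 10
Reactants: 17 (1R,3aR,5S,6R,8S,8aS)-5,6-epoxy-8-hydroxy-3a,6-dimethyl-1-(propan-2-yl)decahydroazulen-1-yl 4-(benzyloxy)-3-methoxybenzoate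
Product: 18 (1R,3aR,5S,6R,8S,8aS)-5,6-epoxy-8-hydroxy-3a,6-dimethyl-1-(propan-2-yl)decahydroazulen-1-yl 4-hydroxy-3-methoxybenzoate
Conditions: H2 (1 atm), Pd/C, EtOAc, 23 °C
Reagents that add atoms: none
Why: Hydrogenolysis of the aryl benzyl ether over palladium on carbon should release the phenol under neutral conditions that leave the trisubstituted epoxide, the tertiary ester and the free secondary alcohol untouched.

**Compound list**

1 | 3-ethoxycyclopent-2-en-1-one | CCOC1=CC(=O)CC1 | starting material
2 | 3-ethoxy-1-(prop-2-en-1-yl)cyclopent-2-en-1-ol (formed as its magnesium alkoxide) | CCOC1=CC(O)(CC=C)CC1 | intermediate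
3 | 3-(prop-2-en-1-yl)cyclopent-2-en-1-one | O=C1C=C(CC=C)CC1 | intermediate
4 | dimethylaluminium (R)-3-methyl-3-(prop-2-en-1-yl)cyclopent-1-en-1-olate | C[Al](C)OC1=C[C@@](C)(CC=C)CC1 | intermediate
5 | (R)-triethyl{[3-methyl-3-(prop-2-en-1-yl)cyclopent-1-en-1-yl]oxy}silane | CC[Si](CC)(CC)OC1=C[C@@](C)(CC=C)CC1 | intermediate
6 | 3-methylbut-3-en-1-ol | CC(=C)CCO | starting material
7 | 3-methylbut-3-enal | CC(=C)CC=O | intermediate
8 | lithium (R)-3-methyl-3-(prop-2-en-1-yl)cyclopent-1-en-1-olate | [Li]OC1=C[C@@](C)(CC=C)CC1 | intermediate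
9 | (2S,3R)-2-[(1S)-1-(lithiooxy)-3-methylbut-3-en-1-yl]-3-methyl-3-(prop-2-en-1-yl)cyclopentan-1-one | O=C1CC[C@](C)(CC=C)[C@H]1[C@@H](O[Li])CC(C)=C | intermediate
10 | (2S,3R)-2-{(1S)-1-[(tert-butyldimethylsilyl)oxy]-3-methylbut-3-en-1-yl}-3-methyl-3-(prop-2-en-1-yl)cyclopentan-1-one | O=C1CC[C@](C)(CC=C)[C@H]1[C@@H](O[Si](C)(C)C(C)(C)C)CC(C)=C | intermediate
11 | (3aR,8S,8aS)-8-[(tert-butyldimethylsilyl)oxy]-3a,6-dimethyl-3,3a,4,7,8,8a-hexahydroazulen-1(2H)-one | O=C1CC[C@]2(C)CC=C(C)C[C@H](O[Si](C)(C)C(C)(C)C)[C@H]21 | intermediate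
12 | (1R,3aR,8S,8aS)-8-[(tert-butyldimethylsilyl)oxy]-3a,6-dimethyl-1-(propan-2-yl)-1,2,3,3a,4,7,8,8a-octahydroazulen-1-ol | O[C@@]1(C(C)C)CC[C@]2(C)CC=C(C)C[C@H](O[Si](C)(C)C(C)(C)C)[C@H]21 | intermediate
13 | 4-(benzyloxy)-3-methoxybenzoic acid | COc1cc(C(O)=O)ccc1OCc1ccccc1 | starting material
14 | 4-(benzyloxy)-3-methoxybenzoyl chloride | COc1cc(C(Cl)=O)ccc1OCc1ccccc1 | intermediate
15 | (1R,3aR,8S,8aS)-8-[(tert-butyldimethylsilyl)oxy]-3a,6-dimethyl-1-(propan-2-yl)-1,2,3,3a,4,7,8,8a-octahydroazulen-1-yl 4-(benzyloxy)-3-methoxybenzoate | COc1cc(C(=O)O[C@@]2(C(C)C)CC[C@]3(C)CC=C(C)C[C@H](O[Si](C)(C)C(C)(C)C)[C@H]32)ccc1OCc1ccccc1 | intermediate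
16 | (1R,3aR,8S,8aS)-8-hydroxy-3a,6-dimethyl-1-(propan-2-yl)-1,2,3,3a,4,7,8,8a-octahydroazulen-1-yl 4-(benzyloxy)-3-methoxybenzoate | COc1cc(C(=O)O[C@@]2(C(C)C)CC[C@]3(C)CC=C(C)C[C@H](O)[C@H]32)ccc1OCc1ccccc1 | intermediate
17 | (1R,3aR,5S,6R,8S,8aS)-5,6-epoxy-8-hydroxy-3a,6-dimethyl-1-(propan-2-yl)decahydroazulen-1-yl 4-(benzyloxy)-3-methoxybenzoate | COc1cc(C(=O)O[C@@]2(C(C)C)CC[C@]3(C)C[C@@H]4O[C@]4(C)C[C@H](O)[C@H]32)ccc1OCc1ccccc1 | intermediate
18 | (1R,3aR,5S,6R,8S,8aS)-5,6-epoxy-8-hydroxy-3a,6-dimethyl-1-(propan-2-yl)decahydroazulen-1-yl 4-hydroxy-3-methoxybenzoate | COc1cc(C(=O)O[C@@]2(C(C)C)CC[C@]3(C)C[C@@H]4O[C@]4(C)C[C@H](O)[C@H]32)ccc1O | target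

**Step count and risks**

Total steps: 10. Longest linear sequence: 8 (steps 1, 2, 4, 5, 7, 8, 9, 10).

Steps most likely to fail:

1. Step 4. The aldol addition may lose its anti preference at C8, because boat transition states can compete with the chair for an E(O) cyclic enolate. The fallback sets out from 12, carried through step 5 as the mixture of C8 epimers, and comes back to the route at 12 as the single (8S) isomer. Bu4NF in THF should remove the silyl ether to give (1R,3aR,8aS)-3a,6-dimethyl-1-(propan-2-yl)-1,2,3,3a,4,7,8,8a-octahydroazulene-1,8-diol F1 as both C8 epimers. Dess–Martin periodinane should oxidise only the secondary hydroxyl to (1R,3aR,8aR)-1-hydroxy-3a,6-dimethyl-1-(propan-2-yl)-2,3,3a,4,7,8a-hexahydroazulen-8(1H)-one F2. Me4NBH(OAc)3 in MeCN/AcOH at −20 °C should then deliver hydride from the C1 oxygen to the same face of the C8 ketone (Evans–Saksena reduction, 1,3-anti diol) to give (1R,3aR,8S,8aS)-3a,6-dimethyl-1-(propan-2-yl)-1,2,3,3a,4,7,8,8a-octahydroazulene-1,8-diol F3. Finally t-BuMe2SiOTf with 2,6-lutidine at −78 °C should silylate only the secondary hydroxyl and return 12.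

2. Step 7. The silyl group may migrate from O8 to the tertiary alkoxide, and acylation of the hindered alkoxide may be slow. The fallback sets out from 13 and 12 and comes back at 15. DCC (0.5 equiv) in CH2Cl2 should convert 13 into 4-(benzyloxy)-3-methoxybenzoic anhydride F4. Catalytic Sc(OTf)3 in MeCN at −20 °C should then acylate the neutral tertiary alcohol 12 with F4, so that no alkoxide is formed and the silyl ether cannot migrate.

3. Step 5. Enolisation of the ketone (followed by β-elimination of the silyloxy group) or β-hydride reduction by the secondary Grignard reagent may compete with addition. The fallback sets out from 11 and comes back at 12. CH2=C(CH3)MgBr with LaCl3·2LiCl in THF should add the smaller 2-propenyl group, which cannot act as a hydride donor, to give (1S,3aR,8S,8aS)-8-[(tert-butyldimethylsilyl)oxy]-3a,6-dimethyl-1-(prop-1-en-2-yl)-1,2,3,3a,4,7,8,8a-octahydroazulen-1-ol F5. H2 with RhCl(PPh3)3 in benzene should then saturate the 1,1-disubstituted alkene in preference to the trisubstituted ring alkene and give 12.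

**Further compounds**

F1 | step 4 | (1R,3aR,8aS)-3a,6-dimethyl-1-(propan-2-yl)-1,2,3,3a,4,7,8,8a-octahydroazulene-1,8-diol (C8 epimers) | O[C@@]1(C(C)C)CC[C@]2(C)CC=C(C)CC(O)[C@H]21
F2 | step 4 | (1R,3aR,8aR)-1-hydroxy-3a,6-dimethyl-1-(propan-2-yl)-2,3,3a,4,7,8a-hexahydroazulen-8(1H)-one | O[C@@]1(C(C)C)CC[C@]2(C)CC=C(C)CC(=O)[C@H]21
F3 | step 4 | (1R,3aR,8S,8aS)-3a,6-dimethyl-1-(propan-2-yl)-1,2,3,3a,4,7,8,8a-octahydroazulene-1,8-diol | O[C@@]1(C(C)C)CC[C@]2(C)CC=C(C)C[C@H](O)[C@H]21
F4 | step 7 | 4-(benzyloxy)-3-methoxybenzoic anhydride | COc1cc(C(=O)OC(=O)c2ccc(OCc3ccccc3)c(OC)c2)ccc1OCc1ccccc1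
F5 | step 5 | (1S,3aR,8S,8aS)-8-[(tert-butyldimethylsilyl)oxy]-3a,6-dimethyl-1-(prop-1-en-2-yl)-1,2,3,3a,4,7,8,8a-octahydroazulen-1-ol | O[C@@]1(C(C)=C)CC[C@]2(C)CC=C(C)C[C@H](O[Si](C)(C)C(C)(C)C)[C@H]21
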